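Start from the amounts. The flasks below differ in their impurity, and the runs made earlier were read at their own times.

| flask | left-handed substrate | right-handed substrate | partner | free catalyst | impurity | added ligand | remark | time |
|---|---|---|---|---|---|---|---|---|
| Friday's | 20 mM | 20 mM | 22 mM | 20 µM | 10 µM | 72 µM | run made earlier |  |
| Wednesday's | 20 mM | 20 mM | 22 mM | 20 µM | 20 µM | 72 µM | run made earlier |  |
| Monday's | 20 mM | 20 mM | 22 mM | 20 µM | 26 µM | 72 µM | run made earlier |  |
| north | 20 mM | 20 mM | 22.0 mM | 20 µM | 13 µM | 72 µM |  | 2.5 min |
| south-east | 20 mM | 20 mM | 22.0 mM | 20 µM | 25 µM | 72 µM |  | 2.5 min |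

| run | time / s | right-handed substrate / % | left-handed substrate / % |
|---|---|---|---|
| Friday's | 12.0 | 45.6 | 42.0 |
| Friday's | 40.0 | 44.6 | 34.7 |
| Friday's | 60.0 | 43.7 | 32.4 |
| Friday's | 120 | 36.9 | 26.9 |
| Wednesday's | 10.0 | 47.8 | 43.3 |
| Wednesday's | 20.0 | 47.3 | 42.7 |
| Wednesday's | 50.0 | 46.3 | 40.2 |
| Wednesday's | 120 | 42.3 | 36.1 |
| Monday's | 25.0 | 46.8 | 43.1 |
| Monday's | 50.0 | 47.5 | 42.2 |
| Monday's | 80.0 | 45.5 | 41.0 |
| Monday's | 120 | 45.6 | 40.5 |

(readings scatter by 1 percentage point)

- free catalyst is single-handed; left-handed substrate and right-handed substrate are mirror images of each other, charged as a racemate, each of them at the stated concentration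
- an excess is the difference of the two amounts in percent of their sum
- an excess is below zero if the other one leads

1. the flask that ends with the higher excess of right-handed substrate over left-handed substrate among what is left of the two, or "neither" when 2 percentage points or less lies between them (north / south-east / neither)
2. excess of right-handed substrate over left-handed substrate among what is left of the two at the end, north
3. excess of right-handed substrate over left-handed substrate among what is left of the two at the end, south-east

Add the two substrates and follow the loss. Friday's, with free catalyst minus impurity at 10.0 µM, loses 24 percentage points from 12.0 s to 120 s. Wednesday's, at 0 µM, loses 13 points from 10.0 s to 120 s. Monday's, at −6.00 µM, loses 3.8 points from 25.0 s to 120 s. Per second, Friday's loses more than Wednesday's, and Wednesday's more than Monday's. So I suspect that impurity takes free catalyst one for one, with the smaller charge as the limiting reagent of that pairing. For north the difference is 7.00 µM. Call free catalyst charged minus impurity charged the surplus. For south-east it is −5.00 µM, below zero, like Monday's.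

Now the chain for north. Scale Friday's loss by surplus and by time, from Friday's first reading to 2.5 min. That gives 21 points, so I estimate that 66.3% of the charge is left in north. Friday's gap, right-handed minus left-handed, averages 10 points over its last three readings. I keep that gap for north, whose surplus is also above zero. My estimate of north's excess, gap over total, is then 15.7%.

The weak link is the scaling, since Wednesday's loses substrate at zero surplus. So I reforge it: put the loss rate on a straight line through Wednesday's and Friday's, and read it at north's surplus. North's estimated loss becomes 26 points, its total 61.5%, and its excess 16.9%. For south-east I take Monday's last reading, 5.92%. On these estimates north leads by 11 points, above the margin.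

The forecast says north, with 14.3% for north (from 11% to 18%) and 6.2% for south-east (from 4.5% to 8%). Its north figure is lower than mine. In its words: “These come from interpolation, and the mechanism is uncertain.”

    free catalyst + left-handed substrate ⇌ catalyst intermediate A (K = 82.0 L mol⁻¹, k = 2.40 × 10⁵ L mol⁻¹ s⁻¹)
    free catalyst + right-handed substrate ⇌ catalyst intermediate B (K = 1100 L mol⁻¹, k = 28000 L mol⁻¹ s⁻¹)
    partner + catalyst intermediate A → free catalyst + left-handed product (k = 8900 L mol⁻¹ s⁻¹)
    partner + catalyst intermediate B → free catalyst + right-handed product (k = 320 L mol⁻¹ s⁻¹)
    left-handed product ⇌ right-handed product (k = 0.00650 s⁻¹)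
    free catalyst + impurity → spent catalyst (k = 91000 L mol⁻¹ s⁻¹)
    free catalyst + added ligand ⇌ idle complex, settled at all times (K = 15000 L mol⁻¹)

The flask gives 17.6% in north and 6.64% in south-east, so north ends higher, inside both forecast ranges. In south-east, a surplus of −5.00 µM means 20.0% of the impurity charge should outlast the free catalyst. At 2.5 min in south-east, 21% of it is left, with spent catalyst at 99.3% of the catalyst charged. Now take the neighbour, south-east with 34.0 µM of free catalyst. Its surplus is 9.00 µM, above zero, its impurity falls to 0.039% of its charge, and its excess ends at 20.3%.

All runs come from a simulation for substances that don't exist, and the scatter is random.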